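**Plan**

1. The target is (R)-5,8-dihydroxy-2-pentadecylchroman-4-one. Retrosynthetically, the two phenols are first masked as benzyl ethers. The pyranone ring is then cut at O1–C2 and at C4–C4a together, giving 2,5-bis(benzyloxy)phenol and (S)-4-pentadecyloxetan-2-one. The lactone goes back to methyl 3-oxooctadecanoate.
2. Enabling feature: O1 and C4a are a phenol oxygen and its only unsubstituted ortho carbon (between O1 and the C5 oxygen of the benzene ring), a 1,3-O,C-dinucleophile. C2–C3–C4 of the pyranone ring have the oxidation pattern of a β-lactone (sp3 C–O at C2, acyl carbon at C4), a strained 1,3-dielectrophile.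
3. Forward: the benzene ring is bought complete (2,5-dihydroxybenzaldehyde, benzylation, Dakin oxidation). The chain is made as the β-lactone (asymmetric hydrogenation, saponification, lactonisation). The pyranone ring, the only ring built, arises in one flask by aryloxide opening of the lactone and Friedel–Crafts closure; hydrogenolysis finishes.
4. Stereochemistry: the single center comes from the (S)-carbinol set by ruthenium/(S)-BINAP hydrogenation. It is retained in the lactonisation and inverted once in the SN2 opening, which gives (R) at C2.

Key step: step 6

Assumption: methyl 3-oxooctadecanoate and 2,5-dihydroxybenzaldehyde are taken as purchasable compounds; the target SMILES is read as (R) at C2.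

**Route**

Step 1
Reactants: 1 2,5-dihydroxybenzaldehyde
Product: 2 2,5-bis(benzyloxy)benzaldehyde
Conditions: BnBr, K2CO3, DMF, 60 °C, under N2
Reagents that add atoms: benzyl bromide, BrCc1ccccc1
Why: Williamson etherification, in which both phenoxides of 1 formed by K2CO3 in DMF should be benzylated by SN2 on benzyl bromide while the aldehyde stays inert; no stereocenter is formed.

Step 2
Reactants: 2 2,5-bis(benzyloxy)benzaldehyde
Product: 4 2,5-bis(benzyloxy)phenol, via formate ester 3 (not isolated)
Conditions: mCPBA, CH2Cl2, 0 °C → rt; then MeOH, K2CO3 (cat.), rt
Reagents that add atoms: mCPBA, OOC(=O)c1cccc(Cl)c1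
Why: Dakin-type Baeyer–Villiger oxidation, in which the electron-rich aryl group migrates to oxygen in the Criegee adduct to give formate 3, whose mild methanolysis should release phenol 4 with both benzyl ethers untouched; no stereocenter is formed.

Step 3
Reactants: 5 methyl 3-oxooctadecanoate
Product: 6 methyl (S)-3-hydroxyoctadecanoate
Conditions: H2 (50 atm), RuCl2[(S)-BINAP] (0.2 mol %), MeOH, 50 °C
Reagents that add atoms: none
Why: Noyori asymmetric hydrogenation of a β-keto ester, in which chelation of the keto ester to the ruthenium hydride of the (S)-BINAP complex fixes the face of hydride delivery and should set C3 as (S), the sense established for unbranched 3-oxoalkanoates.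

Step 4
Reactants: 6 methyl (S)-3-hydroxyoctadecanoate
Product: 8 (S)-3-hydroxyoctadecanoic acid, via lithium carboxylate 7 (not isolated)
Conditions: LiOH·H2O, THF/MeOH/H2O, rt; then 1 M HCl to pH 2
Reagents that add atoms: lithium hydroxide, [Li+].[OH-]
Why: Ester saponification at room temperature, which breaks no bond at the carbinol center and should be too mild to dehydrate the β-hydroxy carboxylate, so the (S) configuration is kept.

Step 5
Reactants: 8 (S)-3-hydroxyoctadecanoic acid
Product: 10 (S)-4-pentadecyloxetan-2-one, via mixed sulfonic anhydride 9 (not isolated)
Conditions: PhSO2Cl, pyridine, 0 °C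
Reagents that add atoms: none
Why: β-Lactonisation by carboxyl activation, in which the acid becomes mixed anhydride 9 and the C3 hydroxyl closes the four-membered ring by 4-exo-trig attack on the acyl carbon, so the C–O bond at the stereocenter is never broken and (S) is retained.

Step 6
Reactants: 4 2,5-bis(benzyloxy)phenol; 10 (S)-4-pentadecyloxetan-2-one
Product: 14 (R)-5,8-bis(benzyloxy)-2-pentadecylchroman-4-one, via sodium aryloxide 11 (not isolated), via sodium 3-aryloxy carboxylate 12 (not isolated), via acyl trifluoroacetate 13 (not isolated)
Conditions: NaH, 15-crown-5, THF, 0 °C; then 10, 0 → 50 °C; THF evaporated; then TFAA, TFA, CH2Cl2, 0 °C → rt; aqueous NaHCO3 work-up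
Reagents that add atoms: none
Why: Formal [3+3] annulation of a phenol (O,C-1,3-dinucleophile) with a β-lactone (1,3-dielectrophile): aryloxide 11 opens the strained lactone 10 by SN2 attack at C4 with alkyl–oxygen cleavage to carboxylate 12, TFAA converts 12 into acyl trifluoroacetate 13, and 13 acylates the arene intramolecularly (Friedel–Crafts). The closest known reaction type is the opening of β-propiolactone or β-butyrolactone by phenoxides to 3-aryloxyalkanoic acids, followed by cycloacylation to chroman-4-ones. The pyranone ring closes in the acylation, a 6-exo-trig attack of the aryl carbon on the activated acyl carbon. The C2 stereocenter is substrate-controlled: backside displacement of the carboxylate inverts (S)-10 to the (R) ether, and the acylation does not touch this center. Two selectivities are needed: attack at C4 over attack at the acyl carbon or deprotonation at C3, which the soft crown-separated aryloxide should favour because acyl attack is reversible (the β-alkoxy aryl ester can return to lactone and aryloxide) whereas carboxylate formation is not; and acylation at one ring carbon, which the tether secures because the only free position ortho to the ether oxygen lies between two oxygen substituents. The work-up is kept near neutral so that the β-aryloxy ketone does not open by retro-oxa-Michael reaction and lose its configuration.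

Step 7
Reactants: 14 (R)-5,8-bis(benzyloxy)-2-pentadecylchroman-4-one
Product: 15 (R)-5,8-dihydroxy-2-pentadecylchroman-4-one
Conditions: H2 (1 atm), 10% Pd/C, EtOAc, rt; filtered and isolated under argon
Reagents that add atoms: none
Why: Heterogeneous hydrogenolysis of the two aryl benzyl ethers under neutral conditions, which should free both phenols without enolising or opening the β-aryloxy ketone, so the C2 configuration is kept, while the chelated aryl ketone and the saturated chain should resist reduction at one atmosphere.

**Compound list**

1 | 2,5-dihydroxybenzaldehyde | O=Cc1cc(O)ccc1O | starting material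
2 | 2,5-bis(benzyloxy)benzaldehyde | O=Cc1cc(OCc2ccccc2)ccc1OCc1ccccc1 | intermediate
3 | 2,5-bis(benzyloxy)phenyl formate (not isolated) | O=COc1cc(OCc2ccccc2)ccc1OCc1ccccc1 | intermediate
4 | 2,5-bis(benzyloxy)phenol | Oc1cc(OCc2ccccc2)ccc1OCc1ccccc1 | intermediate
5 | methyl 3-oxooctadecanoate | CCCCCCCCCCCCCCCC(=O)CC(=O)OC | starting material
6 | methyl (S)-3-hydroxyoctadecanoate | CCCCCCCCCCCCCCC[C@H](O)CC(=O)OC | intermediate
7 | lithium (S)-3-hydroxyoctadecanoate (not isolated) | CCCCCCCCCCCCCCC[C@H](O)CC(=O)[O-].[Li+] | intermediate
8 | (S)-3-hydroxyoctadecanoic acid | CCCCCCCCCCCCCCC[C@H](O)CC(=O)O | intermediate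
9 | (S)-3-hydroxyoctadecanoic benzenesulfonic anhydride (not isolated) | CCCCCCCCCCCCCCC[C@H](O)CC(=O)OS(=O)(=O)c1ccccc1 | intermediate
10 | (S)-4-pentadecyloxetan-2-one | CCCCCCCCCCCCCCC[C@H]1CC(=O)O1 | intermediate
11 | sodium 2,5-bis(benzyloxy)phenoxide (not isolated) | [Na+].[O-]c1cc(OCc2ccccc2)ccc1OCc1ccccc1 | intermediate
12 | sodium (R)-3-[2,5-bis(benzyloxy)phenoxy]octadecanoate (not isolated) | CCCCCCCCCCCCCCC[C@@H](Oc1cc(OCc2ccccc2)ccc1OCc1ccccc1)CC(=O)[O-].[Na+] | intermediate
13 | (R)-3-[2,5-bis(benzyloxy)phenoxy]octadecanoic trifluoroacetic anhydride (not isolated) | CCCCCCCCCCCCCCC[C@@H](Oc1cc(OCc2ccccc2)ccc1OCc1ccccc1)CC(=O)OC(=O)C(F)(F)F | intermediate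
14 | (R)-5,8-bis(benzyloxy)-2-pentadecylchroman-4-one | CCCCCCCCCCCCCCC[C@@H]1CC(=O)c2c(OCc3ccccc3)ccc(OCc3ccccc3)c2O1 | intermediate
15 | (R)-5,8-dihydroxy-2-pentadecylchroman-4-one | CCCCCCCCCCCCCCC[C@@H]1CC(=O)c2c(O)ccc(O)c2O1 | target

**Count and risks**

Total step count: 7. Longest linear sequence: 5 steps (steps 3, 4, 5, 6, 7).

Steps most likely to fail:

Step 6. The aryloxide may attack the acyl carbon or remove a C3 proton of the lactone, leading to ester formation or elimination in place of SN2 displacement at C4. In the acylation half, the acid may cleave or shift a benzyl group. The fallback forms the O–C2 bond by alcohol activation, not by lactone opening. It sets out from phenol 4 and hydroxy ester 6. Mitsunobu etherification (PPh3, DIAD, THF, 0 °C → rt) should give methyl (R)-3-[2,5-bis(benzyloxy)phenoxy]octadecanoate F1 with inversion at C3. Saponification with NaOH in THF/MeOH/H2O should then give the sodium carboxylate. After drying, this salt is compound 12, where the fallback comes back to the route, and it is carried through the TFAA stage of step 6 to 14.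

Step 5. With an acid that has no substituent at C2, intermolecular ester formation or dehydration may outrun the strained four-membered ring closure. The fallback closes the ring by hydroxyl activation, which needs the mirror-image acid. It sets out from keto ester 5. Hydrogenation with RuCl2[(R)-BINAP] should give methyl (R)-3-hydroxyoctadecanoate F2. LiOH should give lithium (R)-3-hydroxyoctadecanoate F3, and acidification gives (R)-3-hydroxyoctadecanoic acid F4. Mitsunobu lactonisation (PPh3, DIAD, THF, −78 °C → rt), in which the carboxylate displaces the oxyphosphonium group at C3 with inversion, should then give the (S)-lactone. The fallback comes back to the route at compound 10.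

Step 7. Prolonged contact with the catalyst may over-reduce the benzylic ketone, and the freed hydroquinone may be oxidised by air during isolation. The fallback removes the benzyl groups without hydrogen. It sets out from 14 and uses BCl3 with pentamethylbenzene as benzyl cation scavenger in CH2Cl2 at −78 °C, followed by a methanol quench under argon. It comes back to the route at target 15. No compound beyond those listed arises on this way (none F0).

Further compounds
F1 | step 6 | methyl (R)-3-[2,5-bis(benzyloxy)phenoxy]octadecanoate | CCCCCCCCCCCCCCC[C@@H](Oc1cc(OCc2ccccc2)ccc1OCc1ccccc1)CC(=O)OC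
F2 | step 5 | methyl (R)-3-hydroxyoctadecanoate | CCCCCCCCCCCCCCC[C@@H](O)CC(=O)OC
F3 | step 5 | lithium (R)-3-hydroxyoctadecanoate | CCCCCCCCCCCCCCC[C@@H](O)CC(=O)[O-].[Li+]
F4 | step 5 | (R)-3-hydroxyoctadecanoic acid | CCCCCCCCCCCCCCC[C@@H](O)CC(=O)O
F0 | step 7 | none | none
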